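**Assumption:** the target has no stereocentre and is achiral, so there is no enantiomer to select; intermediates 6 and 8–15 carry one lactone/carbinol stereocentre (destroyed in step 11) and are used as racemates.

**Retrosynthetic overview**
1. Target 17 ⇐ tetra-MOM keto-aldehyde 16 ⇐ diol 15 ⇐ 3-arylphthalide 14: the diaryl ketone carbon and the formyl carbon are C3 and C1 of a phthalide.
2. Prenyl ⇐ allyl (cross-metathesis) ⇐ aryl bromide (Stille), introduced only after ring A is aromatic.
3. Key disconnection: the bond from phthalide C3 to ring A, made by intermolecular aldol addition of 5-methylcyclohexane-1,3-dione 7 to the aldehyde of hydroxyphthalide 6, with lactonisation; the dione ring is then aromatised to ring A.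
4. 6 ⇐ 3,5-dimethoxybenzaldehyde 1 by dibromination, acetal protection and bromine–lithium exchange/carboxylation.
5. Ring order: ring B is bought aromatic; the lactone ring closes in steps 3–4; ring A comes from 7 and is aromatised in step 5; the lactone is opened in step 10.

**Route**

Step 1
Reactants: 1 3,5-dimethoxybenzaldehyde
Product: 2 2,6-dibromo-3,5-dimethoxybenzaldehyde
Conditions: Br2 (2.2 equiv), AcOH, rt
Reagents that add atoms: bromine, BrBr
Why: Electrophilic aromatic bromination goes twice at the positions para to a methoxy group (C2, C6) rather than at the doubly ortho C4, as is usual for 3,5-dimethoxyaryl compounds.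

Step 2
Reactants: 2 2,6-dibromo-3,5-dimethoxybenzaldehyde
Product: 3 2-(2,6-dibromo-3,5-dimethoxyphenyl)-1,3-dioxolane
Conditions: ethylene glycol, p-TsOH (cat.), toluene, reflux, Dean–Stark
Reagents that add atoms: ethylene glycol, OCCO
Why: Acid-catalysed acetalisation with azeotropic removal of water masks the aldehyde against the organolithium of the next step.

Step 3
Reactants: 3 2-(2,6-dibromo-3,5-dimethoxyphenyl)-1,3-dioxolane
Product: 6 racemic 4-bromo-3-hydroxy-5,7-dimethoxy-2-benzofuran-1(3H)-one, via aryllithium 4 (not isolated), via lithium carboxylate 5 (not isolated)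
Conditions: n-BuLi (1.05 equiv), THF, –78 °C; CO2, –78 °C → rt; then 2 M aq. HCl, THF, rt
Reagents that add atoms: carbon dioxide, O=C=O; water, O
Why: Bromine–lithium exchange with one equivalent of n-BuLi stops after one exchange on the symmetric dibromide, the aryllithium is carboxylated, and aqueous acid cleaves the dioxolane so that the 2-formylbenzoic acid closes to its ring tautomer, the 3-hydroxyphthalide (hemiacetal centre racemic and epimerisable).

Step 4
Reactants: 6 racemic 4-bromo-3-hydroxy-5,7-dimethoxy-2-benzofuran-1(3H)-one; 7 5-methylcyclohexane-1,3-dione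
Product: 9 racemic 4-bromo-3-(2-hydroxy-4-methyl-6-oxocyclohex-1-en-1-yl)-5,7-dimethoxy-2-benzofuran-1(3H)-one, via aldol adduct 8 (not isolated)
Conditions: Et3N (20 mol %), MeCN, 60 °C
Reagents that add atoms: none
Why: Intermolecular aldol addition of the enolate of 7 to the open aldehyde form of 6 joins the two fragments, and the neighbouring carboxyl group lactonises onto the new carbinol carbon (aldol–lactonisation cascade), which traps the 1:1 adduct instead of the usual 2:1 Knoevenagel–Michael product; the new C3 centre forms as a racemate and is removed later.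

Step 5
Reactants: 9 racemic 4-bromo-3-(2-hydroxy-4-methyl-6-oxocyclohex-1-en-1-yl)-5,7-dimethoxy-2-benzofuran-1(3H)-one
Product: 10 racemic 4-bromo-3-(2,6-dimethoxy-4-methylphenyl)-5,7-dimethoxy-2-benzofuran-1(3H)-one
Conditions: I2 (2.2 equiv), MeOH, reflux
Reagents that add atoms: methanol, CO
Why: Iodine–methanol oxidative aromatisation converts the dione into its methyl enol ethers, and α-iodination with loss of HI dehydrogenates the ring to the resorcinol dimethyl ether, while aryl bromide and lactone are inert.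

Step 6
Reactants: 10 racemic 4-bromo-3-(2,6-dimethoxy-4-methylphenyl)-5,7-dimethoxy-2-benzofuran-1(3H)-one
Product: 11 racemic 4-bromo-3-(2,6-dihydroxy-4-methylphenyl)-5,7-dihydroxy-2-benzofuran-1(3H)-one
Conditions: BBr3 (8 equiv), CH2Cl2, –78 °C → rt; then H2O
Reagents that add atoms: none
Why: Lewis-acid ether cleavage with BBr3 removes all four methyl ethers while only a lactone and an aryl bromide are present, before any acid-sensitive alkene is introduced.

Step 7
Reactants: 11 racemic 4-bromo-3-(2,6-dihydroxy-4-methylphenyl)-5,7-dihydroxy-2-benzofuran-1(3H)-one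
Product: 12 racemic 3-[2,6-bis(methoxymethoxy)-4-methylphenyl]-4-bromo-5,7-bis(methoxymethoxy)-2-benzofuran-1(3H)-one
Conditions: MOMCl (6 equiv), i-Pr2NEt (8 equiv), DMAP (cat.), CH2Cl2, 0 → 40 °C
Reagents that add atoms: chloromethyl methyl ether, COCCl
Why: O-Alkylation of the four phenols (Williamson-type etherification) under a mild amine base installs acetal protecting groups that withstand cross-coupling, metathesis, hydride and Swern conditions.

Step 8
Reactants: 12 racemic 3-[2,6-bis(methoxymethoxy)-4-methylphenyl]-4-bromo-5,7-bis(methoxymethoxy)-2-benzofuran-1(3H)-one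
Product: 13 racemic 3-[2,6-bis(methoxymethoxy)-4-methylphenyl]-5,7-bis(methoxymethoxy)-4-(prop-2-en-1-yl)-2-benzofuran-1(3H)-one
Conditions: allylSnBu3 (1.5 equiv), Pd(PPh3)4 (10 mol %), DMF, 100 °C
Reagents that add atoms: allyltributylstannane, C=CC[Sn](CCCC)(CCCC)CCCC
Why: In this Stille cross-coupling zerovalent palladium inserts into the aryl–bromine bond and the allyl group is transferred from tin without touching the lactone or the MOM ethers.

Step 9
Reactants: 13 racemic 3-[2,6-bis(methoxymethoxy)-4-methylphenyl]-5,7-bis(methoxymethoxy)-4-(prop-2-en-1-yl)-2-benzofuran-1(3H)-one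
Product: 14 racemic 3-[2,6-bis(methoxymethoxy)-4-methylphenyl]-5,7-bis(methoxymethoxy)-4-(3-methylbut-2-en-1-yl)-2-benzofuran-1(3H)-one
Conditions: 2-methyl-2-butene (large excess), second-generation Grubbs catalyst RuCl2(=CHPh)(H2IMes)(PCy3) (5 mol %), CH2Cl2, 40 °C
Reagents that add atoms: 2-methyl-2-butene, CC=C(C)C
Why: Olefin cross-metathesis with excess 2-methyl-2-butene converts the terminal allyl alkene into the trisubstituted prenyl alkene and is driven by loss of volatile propene.

Step 10
Reactants: 14 racemic 3-[2,6-bis(methoxymethoxy)-4-methylphenyl]-5,7-bis(methoxymethoxy)-4-(3-methylbut-2-en-1-yl)-2-benzofuran-1(3H)-one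
Product: 15 racemic [2-(hydroxymethyl)-3,5-bis(methoxymethoxy)-6-(3-methylbut-2-en-1-yl)phenyl][2,6-bis(methoxymethoxy)-4-methylphenyl]methanol
Conditions: LiAlH4 (2 equiv), THF, 0 °C → rt; then H2O
Reagents that add atoms: none
Why: Hydride reduction of the lactone with LiAlH4 opens the phthalide to the 1,4-diol without affecting aryl MOM ethers or the isolated alkene, and the carbinol centre stays racemic.

Step 11
Reactants: 15 racemic [2-(hydroxymethyl)-3,5-bis(methoxymethoxy)-6-(3-methylbut-2-en-1-yl)phenyl][2,6-bis(methoxymethoxy)-4-methylphenyl]methanol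
Product: 16 2-[2,6-bis(methoxymethoxy)-4-methylbenzoyl]-4,6-bis(methoxymethoxy)-3-(3-methylbut-2-en-1-yl)benzaldehyde
Conditions: (COCl)2 (4 equiv), DMSO (8 equiv), CH2Cl2, –78 °C; then Et3N (12 equiv), –78 → 0 °C
Reagents that add atoms: none
Why: Swern oxidation activates both hydroxyl groups as alkoxysulfonium ions at –78 °C before base is added, so benzhydrol and primary benzylic alcohol are oxidised together to ketone and aldehyde without lactol formation and return to the lactone; the last stereocentre disappears here.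

Step 12
Reactants: 16 2-[2,6-bis(methoxymethoxy)-4-methylbenzoyl]-4,6-bis(methoxymethoxy)-3-(3-methylbut-2-en-1-yl)benzaldehyde
Product: 17 2-(2,6-dihydroxy-4-methylbenzoyl)-4,6-dihydroxy-3-(3-methylbut-2-en-1-yl)benzaldehyde
Conditions: 3 M aq. HCl, MeOH, 45 °C, short reaction time
Reagents that add atoms: none
Why: Acid-catalysed acetal exchange with methanol cleaves the four aryl MOM ethers (formaldehyde leaves as dimethoxymethane) under dilute conditions of the kind used for other prenylated polyphenols, giving the achiral target.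

**Compound list**
1 | 3,5-dimethoxybenzaldehyde | COc1cc(OC)cc(C=O)c1 | starting material
2 | 2,6-dibromo-3,5-dimethoxybenzaldehyde | COc1cc(OC)c(Br)c(C=O)c1Br | intermediate
3 | 2-(2,6-dibromo-3,5-dimethoxyphenyl)-1,3-dioxolane | COc1cc(OC)c(Br)c(C2OCCO2)c1Br | intermediate
4 | [3-bromo-2-(1,3-dioxolan-2-yl)-4,6-dimethoxyphenyl]lithium (not isolated) | [Li]c1c(OC)cc(OC)c(Br)c1C1OCCO1 | intermediate
5 | lithium 3-bromo-2-(1,3-dioxolan-2-yl)-4,6-dimethoxybenzoate (not isolated) | [Li+].[O-]C(=O)c1c(OC)cc(OC)c(Br)c1C1OCCO1 | intermediate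
6 | racemic 4-bromo-3-hydroxy-5,7-dimethoxy-2-benzofuran-1(3H)-one (ring tautomer of 3-bromo-2-formyl-4,6-dimethoxybenzoic acid) | COc1cc(OC)c2c(c1Br)C(O)OC2=O | intermediate
7 | 5-methylcyclohexane-1,3-dione | CC1CC(=O)CC(=O)C1 | starting material
8 | 3-bromo-2-[hydroxy(2-hydroxy-4-methyl-6-oxocyclohex-1-en-1-yl)methyl]-4,6-dimethoxybenzoic acid (racemic, not isolated) | COc1cc(OC)c(C(=O)O)c(C(O)C2=C(O)CC(C)CC2=O)c1Br | intermediate
9 | racemic 4-bromo-3-(2-hydroxy-4-methyl-6-oxocyclohex-1-en-1-yl)-5,7-dimethoxy-2-benzofuran-1(3H)-one (enol tautomers) | COc1cc(OC)c2c(c1Br)C(OC2=O)C1=C(O)CC(C)CC1=O | intermediate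
10 | racemic 4-bromo-3-(2,6-dimethoxy-4-methylphenyl)-5,7-dimethoxy-2-benzofuran-1(3H)-one | COc1cc(OC)c2c(c1Br)C(OC2=O)c1c(OC)cc(C)cc1OC | intermediate
11 | racemic 4-bromo-3-(2,6-dihydroxy-4-methylphenyl)-5,7-dihydroxy-2-benzofuran-1(3H)-one | Oc1cc(O)c2c(c1Br)C(OC2=O)c1c(O)cc(C)cc1O | intermediate
12 | racemic 3-[2,6-bis(methoxymethoxy)-4-methylphenyl]-4-bromo-5,7-bis(methoxymethoxy)-2-benzofuran-1(3H)-one | COCOc1cc(OCOC)c2c(c1Br)C(OC2=O)c1c(OCOC)cc(C)cc1OCOC | intermediate
13 | racemic 3-[2,6-bis(methoxymethoxy)-4-methylphenyl]-5,7-bis(methoxymethoxy)-4-(prop-2-en-1-yl)-2-benzofuran-1(3H)-one | COCOc1cc(OCOC)c2c(c1CC=C)C(OC2=O)c1c(OCOC)cc(C)cc1OCOC | intermediate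
14 | racemic 3-[2,6-bis(methoxymethoxy)-4-methylphenyl]-5,7-bis(methoxymethoxy)-4-(3-methylbut-2-en-1-yl)-2-benzofuran-1(3H)-one | COCOc1cc(OCOC)c2c(c1CC=C(C)C)C(OC2=O)c1c(OCOC)cc(C)cc1OCOC | intermediate
15 | racemic [2-(hydroxymethyl)-3,5-bis(methoxymethoxy)-6-(3-methylbut-2-en-1-yl)phenyl][2,6-bis(methoxymethoxy)-4-methylphenyl]methanol | COCOc1cc(OCOC)c(CO)c(c1CC=C(C)C)C(O)c1c(OCOC)cc(C)cc1OCOC | intermediate
16 | 2-[2,6-bis(methoxymethoxy)-4-methylbenzoyl]-4,6-bis(methoxymethoxy)-3-(3-methylbut-2-en-1-yl)benzaldehyde | COCOc1cc(OCOC)c(C=O)c(c1CC=C(C)C)C(=O)c1c(OCOC)cc(C)cc1OCOC | intermediate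
17 | 2-(2,6-dihydroxy-4-methylbenzoyl)-4,6-dihydroxy-3-(3-methylbut-2-en-1-yl)benzaldehyde | CC(C)=CCc1c(O)cc(O)c(C=O)c1C(=O)c1c(O)cc(C)cc1O | target

**Totals**
Total step count: 12. Longest linear sequence: 12 steps (1 → 17); 7 enters in step 4.

**Steps most likely to fail, with fallbacks**

Step 5 (aromatisation of the dione ring). Hot acidic methanol may open the acyloxy-substituted benzylic position of 9 or stop at the monomethyl ether; partial methylation is harmless because step 6 removes all methyl groups. The fallback sets out from 9 and replaces the oxidation by halogenation–dehydrohalogenation. N-Chlorosuccinimide in CH2Cl2 chlorinates the dione at C2 to give 4-bromo-3-(1-chloro-4-methyl-2,6-dioxocyclohexyl)-5,7-dimethoxy-2-benzofuran-1(3H)-one F1, which can no longer enolise towards the lactone carbon. Heating with LiCl in DMF at about 130 °C then eliminates HCl and gives the free resorcinol 4-bromo-3-(2,6-dihydroxy-4-methylphenyl)-5,7-dimethoxy-2-benzofuran-1(3H)-one F2. BBr3 cleaves the two remaining methyl ethers and the route is rejoined at 11.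

Step 11 (double oxidation of the diol). The electron-rich benzhydrol may ionise on activation and close to a cyclic ether, or the half-oxidised material may lactolise and return to the lactone. The fallback sets out from 15 and oxidises the two alcohols one after the other. TBSCl/imidazole silylates only the primary alcohol to give {2-[(tert-butyldimethylsilyloxy)methyl]-3,5-bis(methoxymethoxy)-6-(3-methylbut-2-en-1-yl)phenyl}[2,6-bis(methoxymethoxy)-4-methylphenyl]methanol F3. Dess–Martin periodinane buffered with NaHCO3 oxidises the hindered carbinol to {2-[(tert-butyldimethylsilyloxy)methyl]-3,5-bis(methoxymethoxy)-6-(3-methylbut-2-en-1-yl)phenyl}[2,6-bis(methoxymethoxy)-4-methylphenyl]methanone F4. TBAF frees [2-(hydroxymethyl)-3,5-bis(methoxymethoxy)-6-(3-methylbut-2-en-1-yl)phenyl][2,6-bis(methoxymethoxy)-4-methylphenyl]methanone F5, which equilibrates with its cyclic hemiketal, and MnO2 in CH2Cl2 oxidises it through the open form to come back at 16.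

Step 12 (acidic MOM removal next to a prenyl group). The prenyl group may cyclise onto the neighbouring phenol to a chroman or add HCl or methanol. The fallback sets out from 13 and postpones the metathesis until after deprotection, so that only the acid-stable allyl group meets the acid. LiAlH4 reduces 13 to [2-(hydroxymethyl)-3,5-bis(methoxymethoxy)-6-(prop-2-en-1-yl)phenyl][2,6-bis(methoxymethoxy)-4-methylphenyl]methanol F6. Swern oxidation gives 2-[2,6-bis(methoxymethoxy)-4-methylbenzoyl]-4,6-bis(methoxymethoxy)-3-(prop-2-en-1-yl)benzaldehyde F7. HCl/MeOH gives 2-(2,6-dihydroxy-4-methylbenzoyl)-4,6-dihydroxy-3-(prop-2-en-1-yl)benzaldehyde F8. Cross-metathesis of this free polyphenol with excess 2-methyl-2-butene and second-generation Grubbs catalyst RuCl2(=CHPh)(H2IMes)(PCy3) arrives at 17.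

**Further compounds**
F1 | step 5 | racemic 4-bromo-3-(1-chloro-4-methyl-2,6-dioxocyclohexyl)-5,7-dimethoxy-2-benzofuran-1(3H)-one | COc1cc(OC)c2c(c1Br)C(OC2=O)C1(Cl)C(=O)CC(C)CC1=O
F2 | step 5 | racemic 4-bromo-3-(2,6-dihydroxy-4-methylphenyl)-5,7-dimethoxy-2-benzofuran-1(3H)-one | COc1cc(OC)c2c(c1Br)C(OC2=O)c1c(O)cc(C)cc1O
F3 | step 11 | racemic {2-[(tert-butyldimethylsilyloxy)methyl]-3,5-bis(methoxymethoxy)-6-(3-methylbut-2-en-1-yl)phenyl}[2,6-bis(methoxymethoxy)-4-methylphenyl]methanol | COCOc1cc(OCOC)c(CO[Si](C)(C)C(C)(C)C)c(c1CC=C(C)C)C(O)c1c(OCOC)cc(C)cc1OCOC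
F4 | step 11 | {2-[(tert-butyldimethylsilyloxy)methyl]-3,5-bis(methoxymethoxy)-6-(3-methylbut-2-en-1-yl)phenyl}[2,6-bis(methoxymethoxy)-4-methylphenyl]methanone | COCOc1cc(OCOC)c(CO[Si](C)(C)C(C)(C)C)c(c1CC=C(C)C)C(=O)c1c(OCOC)cc(C)cc1OCOC
F5 | step 11 | [2-(hydroxymethyl)-3,5-bis(methoxymethoxy)-6-(3-methylbut-2-en-1-yl)phenyl][2,6-bis(methoxymethoxy)-4-methylphenyl]methanone | COCOc1cc(OCOC)c(CO)c(c1CC=C(C)C)C(=O)c1c(OCOC)cc(C)cc1OCOC
F6 | step 12 | racemic [2-(hydroxymethyl)-3,5-bis(methoxymethoxy)-6-(prop-2-en-1-yl)phenyl][2,6-bis(methoxymethoxy)-4-methylphenyl]methanol | COCOc1cc(OCOC)c(CO)c(c1CC=C)C(O)c1c(OCOC)cc(C)cc1OCOC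
F7 | step 12 | 2-[2,6-bis(methoxymethoxy)-4-methylbenzoyl]-4,6-bis(methoxymethoxy)-3-(prop-2-en-1-yl)benzaldehyde | COCOc1cc(OCOC)c(C=O)c(c1CC=C)C(=O)c1c(OCOC)cc(C)cc1OCOC
F8 | step 12 | 2-(2,6-dihydroxy-4-methylbenzoyl)-4,6-dihydroxy-3-(prop-2-en-1-yl)benzaldehyde | C=CCc1c(O)cc(O)c(C=O)c1C(=O)c1c(O)cc(C)cc1O
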